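## Retrosynthetic overview

1. The C4–CO2H bond is made last (key step). CO2 is attacked by the ring β-carbon of an allylzinc derived from an (R)-3-(bromomethyl)butenolide. This carbon is normally the electrophilic Michael terminus; here it acts as an α-methylene homoenolate. SE2′ attack anti to the C5 chain sets C4, restores the exo-methylene and gives the free acid directly.
2. The bromomethyl butenolide comes from the (R)-5-alkyl-α-methylene-γ-butyrolactone by bromination and dehydrobromination.
3. The lactone (the only ring) and the C5 stereocentre come from Ir-catalysed enantioselective transfer-hydrogenative 2-(alkoxycarbonyl)allylation of 14-hydroxytetradecyl acetate. The C4–C5 bond uses the same polarity-reversed allyl logic.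
4. The alcohol comes from tetradecane-1,14-diol by mono-acetylation; the acetate of the target is carried throughout and no protecting groups are used.

Assumption: the ligand antipode that gives the 5R lactone (Si-face addition to the transient aldehyde) is used; the sense of induction is checked on lactone 7 (chiral HPLC, optical rotation) and the other antipode is taken if needed.

## Route

Step 1
Reactants: 1 tetradecane-1,14-diol
Product: 2 14-hydroxytetradecyl acetate
Conditions: Ac2O (1.0 equiv), pyridine, THF, 0 °C → rt; chromatography, diol and diacetate recycled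
Reagents that add atoms: acetic anhydride, CC(=O)OC(C)=O
Why: Statistical mono-O-acylation of a symmetrical diol (nucleophilic acyl substitution) gives the monoacetate, which is easily separated from diol and diacetate; no stereocentre is involved.

Step 2
Reactants: 3 methyl 2-(hydroxymethyl)acrylate
Product: 4 methyl 2-(acetoxymethyl)acrylate
Conditions: Ac2O, pyridine, CH2Cl2, 0 °C → rt
Reagents that add atoms: acetic anhydride, CC(=O)OC(C)=O
Why: O-Acylation of the Baylis–Hillman alcohol gives an ionisable allylic acetate that serves as the π-allyl precursor for step 3; no stereocentre is involved.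

Step 3
Reactants: 2 14-hydroxytetradecyl acetate; 4 methyl 2-(acetoxymethyl)acrylate
Product: 7 13-[(2R)-4-methylidene-5-oxooxolan-2-yl]tridecyl acetate, via 14-oxotetradecyl acetate 5 (not isolated), via open-chain methyl hydroxy ester 6 (not isolated)
Conditions: [Ir(cod)Cl]2 (2.5 mol %), TMBTP (5 mol %, antipode per assumption), 4-chloro-3-nitrobenzoic acid (10 mol %), Cs2CO3 (20 mol %), THF, 70–90 °C, sealed tube
Reagents that add atoms: none
Why: Ir-catalysed transfer-hydrogenative carbonyl allylation (Krische type, from the alcohol oxidation level): the cyclometalated Ir dehydrogenates 2 to aldehyde 5 and turns the electrophilic allyl acetate 4 into a nucleophilic 2-(methoxycarbonyl)allyl–Ir, which adds to the Si face of 5 through a closed chair transition state fixed by the chiral bisphosphine (sets C5 as R), and hydroxy ester 6 lactonises in the flask.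

Step 4
Reactants: 7 13-[(2R)-4-methylidene-5-oxooxolan-2-yl]tridecyl acetate
Product: 9 13-[(2R)-4-(bromomethyl)-5-oxo-2,5-dihydrofuran-2-yl]tridecyl acetate, via dibromide 8 (not isolated)
Conditions: Br2 (1.05 equiv), CH2Cl2, 0 °C, dark; then Et3N (1.5 equiv), 0 °C, 30 min
Reagents that add atoms: bromine, BrBr
Why: Bromination–dehydrobromination: ionic addition of Br2 to the exocyclic alkene, then E2 loss of HBr towards the ring CH2 gives the conjugated endocyclic butenolide with bromine on the primary allylic carbon; the C5 stereocentre is not involved, and cold, brief base exposure avoids γ-deprotonation.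

Step 5
Reactants: 9 13-[(2R)-4-(bromomethyl)-5-oxo-2,5-dihydrofuran-2-yl]tridecyl acetate
Product: 12 (2R,3S)-2-(13-acetoxytridecyl)-4-methylidene-5-oxooxolane-3-carboxylic acid, via allylzinc bromide 10 (not isolated), via bromozinc carboxylate 11 (not isolated)
Conditions: Zn dust (activated), LiCl, THF, 0 °C, slow addition of 9; then MgCl2, CO2 (1 atm), 0 °C → rt; 1 M HCl
Reagents that add atoms: carbon dioxide, O=C=O
Why: Proposed new method: zinc inserts into the allylic C–Br bond to give allylzinc 10, whose nucleophilic γ-terminus is the butenolide β-carbon (an α-methylene homoenolate, d3); Mg2+-activated CO2 is attacked there through a six-membered SE2′ transition state on the ring face opposite the C5 chain, which sets the carboxyl-bearing carbon as S (trans to the chain) and returns the double bond to the exocyclic position, so acidic work-up gives the free acid directly with the acetate untouched; the closest known reactions are the zinc-mediated Barbier (Dreiding–Schmidt) additions of 3-(bromomethyl)butenolides to aldehydes, which occur at the ring carbon anti to a C5 substituent, and the MgCl2/LiCl-promoted carboxylation of allylic and benzylic zinc halides with CO2.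

## Compound list

1 | tetradecane-1,14-diol | OCCCCCCCCCCCCCCO | starting material
2 | 14-hydroxytetradecyl acetate | CC(=O)OCCCCCCCCCCCCCCO | intermediate
3 | methyl 2-(hydroxymethyl)acrylate | C=C(CO)C(=O)OC | starting material
4 | methyl 2-(acetoxymethyl)acrylate | C=C(COC(C)=O)C(=O)OC | intermediate
5 | 14-oxotetradecyl acetate | CC(=O)OCCCCCCCCCCCCCC=O | intermediate (not isolated)
6 | methyl (4R)-17-acetoxy-4-hydroxy-2-methylideneheptadecanoate | O[C@H](CCCCCCCCCCCCCOC(C)=O)CC(=C)C(=O)OC | intermediate (not isolated)
7 | 13-[(2R)-4-methylidene-5-oxooxolan-2-yl]tridecyl acetate | C=C1C(=O)O[C@H](CCCCCCCCCCCCCOC(C)=O)C1 | intermediate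
8 | 13-[(2R)-4-bromo-4-(bromomethyl)-5-oxooxolan-2-yl]tridecyl acetate (C4 epimers) | O=C1O[C@H](CCCCCCCCCCCCCOC(C)=O)CC1(Br)CBr | intermediate (not isolated)
9 | 13-[(2R)-4-(bromomethyl)-5-oxo-2,5-dihydrofuran-2-yl]tridecyl acetate | O=C1O[C@H](CCCCCCCCCCCCCOC(C)=O)C=C1CBr | intermediate
10 | [(5R)-5-(13-acetoxytridecyl)-2-oxo-2,5-dihydrofuran-3-yl]methylzinc bromide | O=C1O[C@H](CCCCCCCCCCCCCOC(C)=O)C=C1C[Zn]Br | intermediate (not isolated)
11 | bromozinc (2R,3S)-2-(13-acetoxytridecyl)-4-methylidene-5-oxooxolane-3-carboxylate | C=C1C(=O)O[C@H](CCCCCCCCCCCCCOC(C)=O)[C@H]1C(=O)O[Zn]Br | intermediate (not isolated)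
12 | (2R,3S)-2-(13-acetoxytridecyl)-4-methylidene-5-oxooxolane-3-carboxylic acid | C=C1C(=O)O[C@H](CCCCCCCCCCCCCOC(C)=O)[C@H]1C(=O)O | target

## Step count

Total step count: 5 (steps 1–5; step 2 is a one-step side branch).
Longest linear sequence: 4 steps (1 → 2 → 7 → 9 → 12).

## Steps most likely to fail, with fallbacks

Step 5 (highest risk). The ester-bearing allylzinc 10 may be too weak a nucleophile for CO2, or may react through its CH2 terminus. The fallback sets out from 9 and uses an aldehyde, the proven electrophile class for this reagent. An aqueous Barbier reaction with formaldehyde (Zn dust, sat. aq. NH4Cl–THF, formalin, rt) gives the trans alcohol 13-[(2R,3R)-3-(hydroxymethyl)-4-methylidene-5-oxooxolan-2-yl]tridecyl acetate F1. Jones oxidation of its primary alcohol (CrO3, H2SO4, acetone, 0 °C) then gives the acid, and the route is rejoined at 12.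

Step 4. The dehydrobromination may go instead to the exocyclic vinyl bromide, or the amine may erode the C5 configuration of the butenolide. The fallback sets out from 7 and avoids base: Wohl–Ziegler bromination (NBS, cat. AIBN, PhCF3, 80 °C) abstracts the allylic ring hydrogen, and bromine transfer to the resulting allyl radical gives 9. Its allylic isomer 13-[(2R)-3-bromo-4-methylidene-5-oxooxolan-2-yl]tridecyl acetate F2 forms alongside. Both bromides give the same allylzinc on zinc insertion, so the mixture is carried on; the route is rejoined at 9 (F2 enters at 10).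

Step 3. The hydrogen auto-transfer allylation with the electron-poor allyl donor may stall or give low ee with this long-chain alcohol. The fallback sets out from 2 and works at the aldehyde oxidation level with a different metal. Alcohol 2 is oxidised to aldehyde 5 (TEMPO cat., PhI(OAc)2, CH2Cl2). A chromium-catalysed asymmetric Nozaki–Hiyama–Kishi 2-(ethoxycarbonyl)allylation follows, using commercial ethyl 2-(bromomethyl)acrylate (CrCl2 cat., chiral carbazole-bis(oxazoline) ligand, Mn, TMSCl, THF; then dilute HCl). This gives ethyl (4R)-17-acetoxy-4-hydroxy-2-methylideneheptadecanoate F3, which lactonises (TsOH cat., CH2Cl2), and the route is rejoined at 7.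

## Further compounds

F1 | step 5 | 13-[(2R,3R)-3-(hydroxymethyl)-4-methylidene-5-oxooxolan-2-yl]tridecyl acetate | C=C1C(=O)O[C@H](CCCCCCCCCCCCCOC(C)=O)[C@H]1CO
F2 | step 4 | 13-[(2R)-3-bromo-4-methylidene-5-oxooxolan-2-yl]tridecyl acetate (C3 epimers) | C=C1C(=O)O[C@H](CCCCCCCCCCCCCOC(C)=O)C1Br
F3 | step 3 | ethyl (4R)-17-acetoxy-4-hydroxy-2-methylideneheptadecanoate | O[C@H](CCCCCCCCCCCCCOC(C)=O)CC(=C)C(=O)OCC
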